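The target is (3S,6E)-1-(3,4-dihydroxyphenyl)-7-(4-hydroxyphenyl)hept-6-en-3-yl acetate. CIP order at C3 is OAc > CH2CH2Ar > CH2CH2CH=CHAr > H, which gives S.

The enantiomer of the spiro phosphoramidite in Step 5 that directs Si-face attack is chosen by trial. The sense of induction is not established for this substrate pair. It is checked on alcohol 8 by Mosher ester analysis, and both ligand enantiomers are equally available.

## Retrosynthetic overview

1. The endgame is fluoride desilylation and O-acetylation of a tris-TBS (3S)-alcohol.
2. The key disconnection is C3–C4, made by an enantioselective Ni(0)/Et2Zn reductive homoallylation of an aldehyde (C1–C3) with an (E)-1-aryl-1,3-butadiene (C4–C7). One step forms the bond, sets C3 and keeps the E-styrene. This replaces ketone reduction, epoxide opening or metathesis.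
3. The aldehyde comes from dihydrocaffeic acid by esterification, silylation and DIBAL reduction.
4. The diene comes from 4-(TBSO)benzaldehyde and diethyl allylphosphonate by HWE olefination.
5. No rings are formed. Both benzene rings are bought intact.

## Route

**Step 1**
Reactants: 1, 3-(3,4-dihydroxyphenyl)propanoic acid
Product: 2, methyl 3-(3,4-dihydroxyphenyl)propanoate
Conditions: MeOH, cat. H2SO4, reflux, N2
Reagents that add atoms: methanol, CO
Why: Fischer esterification driven by excess MeOH, and the catechol is stable to acid under N2.

**Step 2**
Reactants: 2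
Product: 3, methyl 3-[3,4-bis(tert-butyldimethylsilyloxy)phenyl]propanoate
Conditions: TBSCl (2.4 equiv), imidazole, DMF, rt
Reagents that add atoms: TBSCl, CC(C)(C)[Si](C)(C)Cl
Why: Imidazole-promoted silylation masks the acidic phenols against DIBAL and Et2Zn, and aryl TBS ethers come off later with buffered fluoride without harming an acetate or a styrene.

**Step 3**
Reactants: 3
Product: 4, 3-[3,4-bis(tert-butyldimethylsilyloxy)phenyl]propanal
Conditions: DIBAL-H (1.05 equiv), toluene, −78 °C; MeOH quench at −78 °C, then aq. Rochelle salt
Reagents that add atoms: none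
Why: Partial ester reduction works because the aluminium hemiacetal is stable at −78 °C and collapses to the aldehyde only on work-up, while the aryl silyl ethers are inert.

**Step 4**
Reactants: 5, 4-(tert-butyldimethylsilyloxy)benzaldehyde; 6, diethyl allylphosphonate
Product: 7, (E)-1-[4-(tert-butyldimethylsilyloxy)phenyl]buta-1,3-diene
Conditions: 6, n-BuLi, THF, −78 °C; add 5; then HMPA, −78 °C → rt
Reagents that add atoms: diethyl allylphosphonate (6), C=CCP(=O)(OCC)OCC
Why: Horner–Wadsworth–Emmons olefination of the α-lithiated allylphosphonate, where reversible addition and elimination through the less hindered oxaphosphetane give the terminal E-diene.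

**Step 5 (key step)**
Reactants: 4, the aldehyde; 7, the diene (1.5 equiv)
Product: 8, (3S,6E)-1-[3,4-bis(tert-butyldimethylsilyloxy)phenyl]-7-[4-(tert-butyldimethylsilyloxy)phenyl]hept-6-en-3-ol
Conditions: Ni(acac)2 (5 mol %), SIPHOS-type spirobiindane phosphoramidite (6 mol %, enantiomer chosen for the configuration of 8), Et2Zn (2.5 equiv, added last), THF, 0 °C → rt; aq. NH4Cl
Reagents that add atoms: none (Et2Zn supplies only H at C5; the quench supplies the O–H)
Why: Proposed new method: this is an enantioselective Ni/Et2Zn reductive homoallylation (Tamaru-type diene–aldehyde coupling) applied to a saturated aldehyde and a mono-aryl diene, in which L*Ni(0) binds the s-cis diene and the Zn-activated aldehyde, oxidative cyclisation joins the unsubstituted diene terminus (C4) to the Si face of the carbonyl inside the pocket of the single monodentate ligand and so sets C3 as S, and Et transfer from Zn, β-hydride elimination and C–H reductive elimination at the proximal allyl carbon (C5) then release the zinc alkoxide with the aryl-conjugated E-alkene intact; the closest known reactions are the racemic Ni(acac)2/Et2Zn homoallylation of saturated aldehydes with 1,3-dienes and the spiro-phosphoramidite-controlled asymmetric coupling of aryl aldehydes with 1,4-diaryl-1,3-dienes, which shows the same regiochemistry (H next to the new C–C bond, styrene retained).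

**Step 6**
Reactants: 8
Product: 9, (3S,6E)-1-[3,4-bis(tert-butyldimethylsilyloxy)phenyl]-7-[4-(tert-butyldimethylsilyloxy)phenyl]hept-6-en-3-yl acetate
Conditions: Ac2O, Et3N, cat. DMAP, CH2Cl2, 0 °C → rt
Reagents that add atoms: acetic anhydride, CC(=O)OC(C)=O
Why: DMAP-catalysed O-acylation of the only free hydroxyl breaks no bond to C3, so the S configuration is retained.

**Step 7**
Reactants: 9
Product: 10, (3S,6E)-1-(3,4-dihydroxyphenyl)-7-(4-hydroxyphenyl)hept-6-en-3-yl acetate (target)
Conditions: TBAF (3.3 equiv), AcOH (3.6 equiv), THF, 0 °C, Ar
Reagents that add atoms: none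
Why: Fluoride desilylation of aryl silyl ethers is fast, and the AcOH buffer protonates each phenoxide at once, so there is no acyl transfer from the secondary acetate, no catechol oxidation and no change at the non-activated C3 centre or the E-alkene.

## Compound list

| No. | Name | SMILES | Role |
|---|---|---|---|
| 1 | 3-(3,4-dihydroxyphenyl)propanoic acid | OC(=O)CCc1ccc(O)c(O)c1 | starting material |
| 2 | methyl 3-(3,4-dihydroxyphenyl)propanoate | COC(=O)CCc1ccc(O)c(O)c1 | intermediate |
| 3 | methyl 3-[3,4-bis(TBSO)phenyl]propanoate | COC(=O)CCc1ccc(O[Si](C)(C)C(C)(C)C)c(O[Si](C)(C)C(C)(C)C)c1 | intermediate |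
| 4 | 3-[3,4-bis(TBSO)phenyl]propanal | O=CCCc1ccc(O[Si](C)(C)C(C)(C)C)c(O[Si](C)(C)C(C)(C)C)c1 | intermediate |
| 5 | 4-(TBSO)benzaldehyde | O=Cc1ccc(O[Si](C)(C)C(C)(C)C)cc1 | starting material |
| 6 | diethyl allylphosphonate | C=CCP(=O)(OCC)OCC | starting material |
| 7 | (E)-1-[4-(TBSO)phenyl]buta-1,3-diene | C=C/C=C/c1ccc(O[Si](C)(C)C(C)(C)C)cc1 | intermediate |
| 8 | (3S,6E)-tris-TBS hept-6-en-3-ol | O[C@@H](CC/C=C/c1ccc(O[Si](C)(C)C(C)(C)C)cc1)CCc1ccc(O[Si](C)(C)C(C)(C)C)c(O[Si](C)(C)C(C)(C)C)c1 | intermediate |
| 9 | (3S,6E)-tris-TBS hept-6-en-3-yl acetate | CC(=O)O[C@@H](CC/C=C/c1ccc(O[Si](C)(C)C(C)(C)C)cc1)CCc1ccc(O[Si](C)(C)C(C)(C)C)c(O[Si](C)(C)C(C)(C)C)c1 | intermediate |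
| 10 | (3S,6E)-1-(3,4-dihydroxyphenyl)-7-(4-hydroxyphenyl)hept-6-en-3-yl acetate | CC(=O)O[C@@H](CC/C=C/c1ccc(O)cc1)CCc1ccc(O)c(O)c1 | target |

## Step count and risks

Total steps: 7. Longest linear sequence: 6 (1 → 2 → 3 → 4 → 8 → 9 → 10).

The three steps most likely to fail:

1. **Step 5.** The risks are low ee, an unknown sense of induction, competing ethyl addition and some of the skipped-alkene regioisomer.
   - The fallback is reagent-controlled lithiation–borylation in place of catalyst control.
   - Fully reduce 3 to the alcohol and convert it to the N,N-diisopropylcarbamate.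
   - Deprotonate with s-BuLi/(−)-sparteine in Et2O at −78 °C, which removes the pro-S hydrogen.
   - Trap with the B-[(E)-4-arylbut-3-enyl]-9-BBN made from 7 and 9-BBN.
   - A stereospecific 1,2-metallate shift (retention on borylation, inversion on carbamate displacement) followed by NaBO3 oxidation gives the same (S)-8 with a predictable sense, at a cost of two extra steps.

2. **Step 4.** The risks are α/γ attack of the allyl anion, E/Z leakage, silyl loss in HMPA and diene polymerisation. The fallback moves the disconnection to the terminal alkene. Silylate commercial (E)-4-hydroxycinnamaldehyde and methylenate it with Ph3P=CH2, so the E-styrene geometry is bought rather than made.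

3. **Step 7.** The risks are acetate loss or transfer to a phenoxide and catechol oxidation. The fallback changes the protecting-group logic.
   - Desilylate 8 first and peracetylate to the tetraacetate.
   - Cleave only the three aryl acetates with NH4OAc in aq. MeOH or with hydrazine acetate.
   - Aryl acetates are far more reactive than the secondary alkyl acetate, which stays in place.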